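Everything rests on closing the α-methylene-γ-lactone (ring O1–C2–C3–C3a–C7a; target benzofuranone locants are used throughout) last, at C3–C3a. The feature exploited is the C3a methylene that lies between the two equatorial carbinol carbons C4 and C7a of the chair cyclohexane ring: a rhodium carbenoid on the C7a ester oxygen inserts into its equatorial C–H bond with retention, which gives the trans ring fusion, and Horner–Wadsworth–Emmons olefination in the same flask delivers the exocyclic methylene. The precursor is a cyclohexyl diazophosphonoacetate whose C4, C6, C7 and C7a centres are all relayed from one desymmetrisation of a meso 3,5-bis(silyloxy)cyclohexanone; the hydroxypropenyl arm is masked as a ketone.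

Key step: step 14

Assumption: the (S,S)-configured lithium amide is taken to remove the axial hydrogen of the α-carbon that becomes C7; the sense is not secured on this ketone, and the enantiomeric base would be used otherwise.

Abbreviations: TBS = tert-butyldimethylsilyl, TBDPS = tert-butyldiphenylsilyl.

Step 1
Reactants: 1 cis,cis-cyclohexane-1,3,5-triol
Product: 2 all-cis-3,5-bis(TBS-oxy)cyclohexan-1-ol (meso)
Conditions: TBSCl (2.0 equiv), imidazole, DMF, 0 °C to rt
Reagents that add atoms: tert-butyldimethylsilyl chloride, CC(C)(C)[Si](C)(C)Cl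
Why: Silyl ether formation; the three hydroxyls of the all-cis triol are equivalent, so the statistical bis-ether is one meso compound that should be separable from mono- and tris-ether, and no stereocentre is created.

Step 2
Reactants: 2 all-cis-3,5-bis(TBS-oxy)cyclohexan-1-ol
Product: 3 cis-3,5-bis(TBS-oxy)cyclohexan-1-one (meso)
Conditions: Dess–Martin periodinane, CH2Cl2, rt
Reagents that add atoms: none
Why: Dess–Martin oxidation gives the meso ketone whose carbonyl carbon becomes C6 and whose two ether carbons, already cis, become C4 and C7a.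

Step 3
Reactants: 3 cis-3,5-bis(TBS-oxy)cyclohexan-1-one; 4 2-(TBDPS-oxy)acetaldehyde
Product: 6 aldol adduct carrying the 2-(TBDPS-oxy)-1-hydroxyethyl arm on C7, via lithium enolate 5 (not isolated)
Conditions: bis[(S)-1-phenylethyl]amine, n-BuLi, LiCl, THF, −78 °C; 3, −100 °C; then 4, −78 °C; aq. NH4Cl
Reagents that add atoms: none
Why: Enantioselective deprotonation of the meso ketone by a C2-symmetric chiral lithium amide (desymmetrisation) decides which α-carbon becomes C7 and so fixes the absolute configuration at C4 and C7a, and the enolate then adds to the aldehyde (aldol addition); the centres at C7 and at the carbinol carbon are left uncontrolled because steps 4, 5 and 7 erase and reset them.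

Step 4
Reactants: 6 aldol adduct
Product: 7 2-[2-(TBDPS-oxy)acetyl]-cis-3,5-bis(TBS-oxy)cyclohexan-1-one (enolised β-diketone)
Conditions: Dess–Martin periodinane, CH2Cl2, 0 °C to rt
Reagents that add atoms: none
Why: Dess–Martin oxidation of the β-hydroxy ketone under non-basic conditions should give the 2-acylcyclohexanone without β-elimination of the C7a silyloxy group.

Step 5
Reactants: 7 β-diketone
Product: 8 enol triflate (C6–OTf, double bond C6=C7)
Conditions: Tf2O, iPr2NEt, CH2Cl2, −78 °C
Reagents that add atoms: trifluoromethanesulfonic anhydride, O=S(=O)(OS(=O)(=O)C(F)(F)F)C(F)(F)F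
Why: O-sulfonylation of the endocyclic enol of the 2-acylcyclohexanone (enol triflate formation) places the leaving group on C6 and the double bond between C6 and C7.

Step 6
Reactants: 8 enol triflate
Product: 9 1-[2-ethenyl-cis-4,6-bis(TBS-oxy)cyclohex-1-en-1-yl]-2-(TBDPS-oxy)ethan-1-one (dienone)
Conditions: CH2=CHSnBu3, Pd(PPh3)4 (5 mol %), LiCl, THF, 65 °C
Reagents that add atoms: tributyl(vinyl)stannane, C=C[Sn](CCCC)(CCCC)CCCC
Why: Stille cross-coupling of the electron-poor vinyl triflate under zerovalent palladium catalysis installs the C6 vinyl group; no stereocentre is involved.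

Step 7
Reactants: 9 dienone
Product: 10 ketone with the C6 quaternary centre (methyl and C7 acyl on one face; vinyl and both silyloxy groups on the other)
Conditions: MeLi, CuBr·SMe2, BF3·OEt2, THF, −78 °C; aq. NH4Cl
Reagents that add atoms: methyllithium, [Li]C
Why: Conjugate addition of the organocopper–boron trifluoride reagent MeCu·BF3, which adds 1,4 rather than 1,6 to dienyl carbonyl compounds and tolerates β,β-disubstitution: methyl enters C6 axially, anti to the equatorial C4 silyl ether (and to the C7a ether), so methyl is trans and vinyl cis to both oxygens, and protonation of the enolate from the face away from the new axial methyl places the C7 acyl group equatorial.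

Step 8
Reactants: 10 bis-TBS ether
Product: 11 C4,C7a-diol
Conditions: HF·pyridine, pyridine, THF, 0 °C to rt
Reagents that add atoms: none
Why: Acidic fluoride desilylation should remove the two secondary TBS ethers while the bulkier, more acid-stable primary TBDPS ether survives.

Step 9
Reactants: 12 (R)-4-hydroxydihydrofuran-2(3H)-one
Product: 15 (R)-4-hydroxy-3-methylidenedihydrofuran-2(3H)-one, via Mannich base 13 (not isolated), via ammonium iodide 14 (not isolated)
Conditions: LDA (2.2 equiv), THF, −78 °C; CH2=NMe2+ I−, −78 to 0 °C; aq. NH4Cl; MeI, MeOH, rt; aq. NaHCO3, CH2Cl2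
Reagents that add atoms: N,N-dimethylmethyleneiminium iodide (Eschenmoser's salt), C=[N+](C)C.[I-]
Why: α-Methylenation by aminomethylation of the alkoxide–enolate dianion (Mannich reaction), quaternisation and base-induced elimination of trimethylamine; the carbinol stereocentre is not involved.

Step 10
Reactants: 15 (R)-4-hydroxy-3-methylidenedihydrofuran-2(3H)-one
Product: 18 (3R)-3,4-bis(TBS-oxy)-2-methylidenebutanoic acid, via lithium carboxylate 16 (not isolated), via silyl ester 17 (not isolated)
Conditions: LiOH·H2O (1.05 equiv), THF/H2O, 0 °C; evaporation; TBSCl (3.5 equiv), imidazole, DMF, rt; AcOH/THF/H2O, rt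
Reagents that add atoms: lithium hydroxide, [Li+].[OH-]; tert-butyldimethylsilyl chloride, CC(C)(C)[Si](C)(C)Cl
Why: Saponification of the lactone (hydroxide should attack the lactone carbonyl faster than it adds to the acrylate at 0 °C), persilylation and selective hydrolysis of the labile silyl ester give the protected acid with the stereocentre unchanged.

Step 11
Reactants: 11 C4,C7a-diol; 18 (3R)-3,4-bis(TBS-oxy)-2-methylidenebutanoic acid
Product: 19 C4 mono-ester (C7a hydroxyl free)
Conditions: DCC, DMAP (0.1 equiv), CH2Cl2, −20 to 0 °C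
Reagents that add atoms: none
Why: Steglich esterification; the equatorial C4 hydroxyl has two CH2 neighbours, whereas the C7a hydroxyl is flanked by the C7 acyl branch and hydrogen-bonded to its ketone, so the hindered acyl donor should react at C4 first.

Step 12
Reactants: 19 C4 mono-ester; 20 2-(diethoxyphosphoryl)acetic acid
Product: 21 C7a (diethoxyphosphoryl)acetate
Conditions: DCC, DMAP (0.2 equiv), CH2Cl2, rt
Reagents that add atoms: none
Why: Steglich esterification of the remaining C7a hydroxyl with the small phosphonoacetic acid.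

Step 13
Reactants: 21 C7a (diethoxyphosphoryl)acetate
Product: 22 C7a diazo(diethoxyphosphoryl)acetate
Conditions: 4-AcNHC6H4SO2N3, DBU, MeCN, 0 °C
Reagents that add atoms: 4-acetamidobenzenesulfonyl azide, CC(=O)Nc1ccc(cc1)S(=O)(=O)N=[N+]=[N-]
Why: Regitz diazo transfer to the doubly activated methylene, which is far more acidic than the hindered C7–H, so the β-acyloxy ketone should not be enolised.

Step 14
Reactants: 22 C7a diazo(diethoxyphosphoryl)acetate
Product: 24 trans-fused 3-methylidene lactone with the C7 keto arm, via phosphono lactone 23 (not isolated)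
Conditions: Rh2(O2CC7H15)4 (2 mol %), CH2Cl2, 45 °C, slow addition of 22; then THF, KOtBu (1.0 equiv), 0 °C; (CH2O)n, 0 °C to rt
Reagents that add atoms: paraformaldehyde (formaldehyde), C=O
Why: Rh2(O2CC7H15)4 decomposes the diazo ester to an electrophilic divalent rhodium carbenoid on the C7a ester, which inserts through a concerted three-centre transition state into the equatorial C3a–H bond, and the resulting phosphonate is deprotonated and olefinated with formaldehyde (Horner–Wadsworth–Emmons) to the exocyclic methylene. The closest known reaction type is the one-pot C–H insertion/olefination of α-diazo-α-(diethoxyphosphoryl)acetates of cyclohexanols to trans-fused α-methylene-γ-butyrolactones. The lactone ring (O1, C2, C3, C3a, C7a) closes by 1,5 C–H insertion, formally a 5-exo closure of C3 onto C3a. C3a is set by retention at the inserted bond: the chair is locked by the equatorial C4, C7 and C7a substituents and the axial C6 methyl, the C7a–O bond is equatorial, and of the two C3a hydrogens gauche to it the equatorial one (trans to O1) is the one such carbenoids prefer, which gives the trans ring fusion, while C3 becomes planar in the olefination. The step needs site selectivity over C7–H and over the π bonds, and the substrate secures it because C7–H is axial, tertiary and α to the ketone (electron-poor), the hydroxypropenyl alkene is still masked as that ketone, the C6 vinyl group is 1,3-diequatorial to the ester and would need a seven-membered ring, and both acrylate units are electron-poor. The price is inductive deactivation of C3a–H by the C4 acyloxy group, which is why the diazo ester is added slowly.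

Step 15
Reactants: 24 keto lactone
Product: 25 tris-silyl ether of the target
Conditions: Zn, CH2Br2, TiCl4, THF/CH2Cl2, 0 °C to rt
Reagents that add atoms: dibromomethane, BrCBr
Why: Takai–Lombardo methylenation; the non-basic zinc–titanium methylene reagent should convert the ketone into the 1,1-disubstituted alkene without epimerising C7, opening the β-acyloxy ketone, or touching the lactone, the ester or their conjugated alkenes.

Step 16
Reactants: 25 tris-silyl ether of the target
Product: 26 target
Conditions: HF·pyridine, pyridine, THF, 0 °C to rt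
Reagents that add atoms: none
Why: Global desilylation under buffered acidic fluoride, chosen over basic fluoride so that the freed γ-hydroxy ester side chain does not lactonise with loss of the C4 alcohol and nothing adds to the two acrylate units.

Compound list
1 | cis,cis-cyclohexane-1,3,5-triol (all-cis, achiral) | O[C@@H]1C[C@H](O)C[C@H](O)C1 | starting material
2 | all-cis-3,5-bis(tert-butyldimethylsilyloxy)cyclohexan-1-ol (meso) | O[C@@H]1C[C@H](O[Si](C)(C)C(C)(C)C)C[C@H](O[Si](C)(C)C(C)(C)C)C1 | intermediate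
3 | cis-3,5-bis(tert-butyldimethylsilyloxy)cyclohexan-1-one (meso; C=O is the future C6, the ether carbons the future C4 and C7a) | O=C1C[C@H](O[Si](C)(C)C(C)(C)C)C[C@H](O[Si](C)(C)C(C)(C)C)C1 | intermediate
4 | 2-(tert-butyldiphenylsilyloxy)acetaldehyde | O=CCO[Si](c1ccccc1)(c1ccccc1)C(C)(C)C | starting material
5 | lithium enolate of 3 with the double bond C6=C7 (one enantiomer; silyl ethers cis) | C1[C@H](O[Si](C)(C)C(C)(C)C)C[C@H](O[Si](C)(C)C(C)(C)C)C=C1O[Li] | intermediate
6 | 2-[2-(tert-butyldiphenylsilyloxy)-1-hydroxyethyl]-cis-3,5-bis(tert-butyldimethylsilyloxy)cyclohexan-1-one, arm on C7; C4 and C7a as in the target, C7 and the carbinol carbon as mixtures | O=C1C[C@H](O[Si](C)(C)C(C)(C)C)C[C@H](O[Si](C)(C)C(C)(C)C)C1C(O)CO[Si](c2ccccc2)(c2ccccc2)C(C)(C)C | intermediate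
7 | 2-[2-(tert-butyldiphenylsilyloxy)acetyl]-cis-3,5-bis(tert-butyldimethylsilyloxy)cyclohexan-1-one (enolised; C7 not a fixed centre) | O=C1C[C@H](O[Si](C)(C)C(C)(C)C)C[C@H](O[Si](C)(C)C(C)(C)C)C1C(=O)CO[Si](c2ccccc2)(c2ccccc2)C(C)(C)C | intermediate
8 | 2-[2-(tert-butyldiphenylsilyloxy)acetyl]-cis-3,5-bis(tert-butyldimethylsilyloxy)cyclohex-1-en-1-yl trifluoromethanesulfonate | C1[C@H](O[Si](C)(C)C(C)(C)C)C[C@H](O[Si](C)(C)C(C)(C)C)C(C(=O)CO[Si](c2ccccc2)(c2ccccc2)C(C)(C)C)=C1OS(=O)(=O)C(F)(F)F | intermediate
9 | 1-[2-ethenyl-cis-4,6-bis(tert-butyldimethylsilyloxy)cyclohex-1-en-1-yl]-2-(tert-butyldiphenylsilyloxy)ethan-1-one | C1[C@H](O[Si](C)(C)C(C)(C)C)C[C@H](O[Si](C)(C)C(C)(C)C)C(C(=O)CO[Si](c2ccccc2)(c2ccccc2)C(C)(C)C)=C1C=C | intermediate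
10 | 1-[2-ethenyl-2-methyl-4,6-bis(tert-butyldimethylsilyloxy)cyclohexyl]-2-(tert-butyldiphenylsilyloxy)ethan-1-one; vinyl and both silyloxy groups on one face, methyl and acyl on the other (C4, C6, C7, C7a as in the target) | C=C[C@]1(C)C[C@H](O[Si](C)(C)C(C)(C)C)C[C@H](O[Si](C)(C)C(C)(C)C)[C@H]1C(=O)CO[Si](c2ccccc2)(c2ccccc2)C(C)(C)C | intermediate
11 | 1-(2-ethenyl-4,6-dihydroxy-2-methylcyclohexyl)-2-(tert-butyldiphenylsilyloxy)ethan-1-one, configuration as in 10 | C=C[C@]1(C)C[C@H](O)C[C@H](O)[C@H]1C(=O)CO[Si](c2ccccc2)(c2ccccc2)C(C)(C)C | intermediate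
12 | (R)-4-hydroxydihydrofuran-2(3H)-one | O=C1C[C@@H](O)CO1 | starting material
13 | (4R)-3-[(dimethylamino)methyl]-4-hydroxydihydrofuran-2(3H)-one (C3 epimers) | CN(C)CC1C(=O)OC[C@@H]1O | intermediate
14 | [(4R)-4-hydroxy-2-oxooxolan-3-yl]methyl(trimethyl)ammonium iodide | C[N+](C)(C)CC1C(=O)OC[C@@H]1O.[I-] | intermediate
15 | (R)-4-hydroxy-3-methylidenedihydrofuran-2(3H)-one | C=C1C(=O)OC[C@@H]1O | intermediate
16 | lithium (3R)-3,4-dihydroxy-2-methylidenebutanoate | [Li+].[O-]C(=O)C(=C)[C@@H](O)CO | intermediate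
17 | tert-butyldimethylsilyl (3R)-3,4-bis(tert-butyldimethylsilyloxy)-2-methylidenebutanoate | CC(C)(C)[Si](C)(C)OC(=O)C(=C)[C@@H](O[Si](C)(C)C(C)(C)C)CO[Si](C)(C)C(C)(C)C | intermediate
18 | (3R)-3,4-bis(tert-butyldimethylsilyloxy)-2-methylidenebutanoic acid | OC(=O)C(=C)[C@@H](O[Si](C)(C)C(C)(C)C)CO[Si](C)(C)C(C)(C)C | intermediate
19 | C4 ester of diol 11 with acid 18 (C7a hydroxyl free) | C=C[C@]1(C)C[C@H](OC(=O)C(=C)[C@@H](O[Si](C)(C)C(C)(C)C)CO[Si](C)(C)C(C)(C)C)C[C@H](O)[C@H]1C(=O)CO[Si](c2ccccc2)(c2ccccc2)C(C)(C)C | intermediate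
20 | 2-(diethoxyphosphoryl)acetic acid | CCOP(=O)(CC(=O)O)OCC | starting material
21 | C7a (diethoxyphosphoryl)acetate of 19 | C=C[C@]1(C)C[C@H](OC(=O)C(=C)[C@@H](O[Si](C)(C)C(C)(C)C)CO[Si](C)(C)C(C)(C)C)C[C@H](OC(=O)CP(=O)(OCC)OCC)[C@H]1C(=O)CO[Si](c2ccccc2)(c2ccccc2)C(C)(C)C | intermediate
22 | C7a diazo(diethoxyphosphoryl)acetate of 19 | C=C[C@]1(C)C[C@H](OC(=O)C(=C)[C@@H](O[Si](C)(C)C(C)(C)C)CO[Si](C)(C)C(C)(C)C)C[C@H](OC(=O)C(=[N+]=[N-])P(=O)(OCC)OCC)[C@H]1C(=O)CO[Si](c2ccccc2)(c2ccccc2)C(C)(C)C | intermediate
23 | trans-fused 3-(diethoxyphosphoryl)-2-oxooctahydrobenzofuran with the C4 ester and the C7 2-(silyloxy)acetyl arm (C3 epimers) | C=C[C@]1(C)C[C@H](OC(=O)C(=C)[C@@H](O[Si](C)(C)C(C)(C)C)CO[Si](C)(C)C(C)(C)C)[C@H]2C(P(=O)(OCC)OCC)C(=O)O[C@@H]2[C@H]1C(=O)CO[Si](c3ccccc3)(c3ccccc3)C(C)(C)C | intermediate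
24 | trans-fused 3-methylidene-2-oxooctahydrobenzofuran with the C4 ester and the C7 2-(tert-butyldiphenylsilyloxy)acetyl arm; ring centres as in the target | C=C[C@]1(C)C[C@H](OC(=O)C(=C)[C@@H](O[Si](C)(C)C(C)(C)C)CO[Si](C)(C)C(C)(C)C)[C@H]2C(=C)C(=O)O[C@@H]2[C@H]1C(=O)CO[Si](c3ccccc3)(c3ccccc3)C(C)(C)C | intermediate
25 | target with the side-chain diol as bis-TBS ether and the allylic alcohol as TBDPS ether | C=C[C@]1(C)C[C@H](OC(=O)C(=C)[C@@H](O[Si](C)(C)C(C)(C)C)CO[Si](C)(C)C(C)(C)C)[C@H]2C(=C)C(=O)O[C@@H]2[C@H]1C(=C)CO[Si](c3ccccc3)(c3ccccc3)C(C)(C)C | intermediate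
26 | [(3aR,4S,6S,7R,7aR)-6-ethenyl-7-(3-hydroxyprop-1-en-2-yl)-6-methyl-3-methylidene-2-oxooctahydro-1-benzofuran-4-yl] (3R)-3,4-dihydroxy-2-methylidenebutanoate | C=C[C@]1(C)C[C@H](OC(=O)C(=C)[C@@H](O)CO)[C@H]2C(=C)C(=O)O[C@@H]2[C@H]1C(=C)CO | target

Total step count: 16. Longest linear sequence: 14 (steps 1–8 and 11–16; steps 9–10 make the side-chain acid).

Steps most likely to fail

1. Step 14. What may go wrong: insertion into C3a–H is slowed by the inductive pull of the neighbouring C4 acyloxy group, so carbene dimerisation, capture of adventitious water or attack on the side chain takes over. The fallback runs the insertion before the C4 acylation. It sets out from 11: the less hindered C4 hydroxyl is silylated (Et3SiCl, imidazole, CH2Cl2, −40 °C) to the triethylsilyl ether F1. Esterification of the C7a hydroxyl with 20 (DCC, DMAP) gives the phosphonoacetate F2, and diazo transfer (4-AcNHC6H4SO2N3, DBU) gives the diazo ester F3. The rhodium-catalysed insertion, now next to a silyl ether and without the side chain, gives the phosphono lactone F4 (not isolated), which is olefinated with formaldehyde to the methylene lactone F5. AcOH/THF/H2O removes the triethylsilyl group to give the alcohol F6, and esterification with 18 (DCC, DMAP) comes back to the route at 24.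

2. Step 7. What may go wrong: 1,6-addition at the vinyl terminus instead of 1,4-addition at the hindered C6, electrocyclisation of the cis-dienone to a 2H-pyran, or loss of the C7a silyloxy group from the enolate. The fallback builds the vinyl group after the quaternary centre. It sets out from 8: Stille coupling with tributyl[(4-methoxybenzyloxy)methyl]stannane (Pd(PPh3)4, LiCl) gives the enone F7, which has no 1,6 position. MeCu·BF3 adds methyl to C6 with the same facial preference to give the ketone F8. DDQ removes the 4-methoxybenzyl group to give the primary alcohol F9, and Dess–Martin oxidation gives the neopentyl aldehyde F10. Wittig methylenation (Ph3P=CH2, THF, −78 to 0 °C), much faster at the aldehyde than at the hindered ketone, comes back to the route at 10.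

3. Step 3. What may go wrong: incomplete discrimination of the enantiotopic α-hydrogens, β-elimination of silyloxide from the lithium enolate while it waits for the aldehyde, or proton transfer between aldolate and enolate. The fallback uses an internal quench followed by a Lewis-acid aldol. It sets out from 3: deprotonation with the same chiral amide in the presence of Me3SiCl at −100 °C gives the trimethylsilyl enol ether F11, whose enantiomeric purity can be checked before it is used. Mukaiyama aldol addition of F11 to 4 (BF3·OEt2, CH2Cl2, −78 °C) comes back to the route at 6.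

Further compounds
F1 | step 14 | C4 triethylsilyl ether of diol 11 (C7a hydroxyl free) | C=C[C@]1(C)C[C@H](O[Si](CC)(CC)CC)C[C@H](O)[C@H]1C(=O)CO[Si](c2ccccc2)(c2ccccc2)C(C)(C)C
F2 | step 14 | C7a (diethoxyphosphoryl)acetate of F1 | C=C[C@]1(C)C[C@H](O[Si](CC)(CC)CC)C[C@H](OC(=O)CP(=O)(OCC)OCC)[C@H]1C(=O)CO[Si](c2ccccc2)(c2ccccc2)C(C)(C)C
F3 | step 14 | C7a diazo(diethoxyphosphoryl)acetate of F1 | C=C[C@]1(C)C[C@H](O[Si](CC)(CC)CC)C[C@H](OC(=O)C(=[N+]=[N-])P(=O)(OCC)OCC)[C@H]1C(=O)CO[Si](c2ccccc2)(c2ccccc2)C(C)(C)C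
F4 | step 14 | trans-fused 3-(diethoxyphosphoryl) lactone with C4 triethylsilyl ether and C7 keto arm | C=C[C@]1(C)C[C@H](O[Si](CC)(CC)CC)[C@H]2C(P(=O)(OCC)OCC)C(=O)O[C@@H]2[C@H]1C(=O)CO[Si](c3ccccc3)(c3ccccc3)C(C)(C)C
F5 | step 14 | trans-fused 3-methylidene lactone with C4 triethylsilyl ether and C7 keto arm | C=C[C@]1(C)C[C@H](O[Si](CC)(CC)CC)[C@H]2C(=C)C(=O)O[C@@H]2[C@H]1C(=O)CO[Si](c3ccccc3)(c3ccccc3)C(C)(C)C
F6 | step 14 | C4 alcohol of F5 | C=C[C@]1(C)C[C@H](O)[C@H]2C(=C)C(=O)O[C@@H]2[C@H]1C(=O)CO[Si](c3ccccc3)(c3ccccc3)C(C)(C)C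
F7 | step 7 | 1-[2-[(4-methoxybenzyloxy)methyl]-cis-4,6-bis(tert-butyldimethylsilyloxy)cyclohex-1-en-1-yl]-2-(tert-butyldiphenylsilyloxy)ethan-1-one | C1[C@H](O[Si](C)(C)C(C)(C)C)C[C@H](O[Si](C)(C)C(C)(C)C)C(C(=O)CO[Si](c2ccccc2)(c2ccccc2)C(C)(C)C)=C1COCc3ccc(OC)cc3
F8 | step 7 | methyl adduct of F7 (C6 quaternary; methyl trans to both silyloxy groups, acyl equatorial) | COc1ccc(COC[C@]2(C)C[C@H](O[Si](C)(C)C(C)(C)C)C[C@H](O[Si](C)(C)C(C)(C)C)[C@H]2C(=O)CO[Si](c3ccccc3)(c3ccccc3)C(C)(C)C)cc1
F9 | step 7 | C6 hydroxymethyl compound from F8 | OC[C@]1(C)C[C@H](O[Si](C)(C)C(C)(C)C)C[C@H](O[Si](C)(C)C(C)(C)C)[C@H]1C(=O)CO[Si](c2ccccc2)(c2ccccc2)C(C)(C)C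
F10 | step 7 | C6 carbaldehyde from F9 | O=C[C@]1(C)C[C@H](O[Si](C)(C)C(C)(C)C)C[C@H](O[Si](C)(C)C(C)(C)C)[C@H]1C(=O)CO[Si](c2ccccc2)(c2ccccc2)C(C)(C)C
F11 | step 3 | trimethylsilyl enol ether of 3 (double bond C6=C7) | C1[C@H](O[Si](C)(C)C(C)(C)C)C[C@H](O[Si](C)(C)C(C)(C)C)C=C1O[Si](C)(C)C
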